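The data were computed with constants of no real substance, and the scatter is random.

I start with the easiest step there is: I add up the columns of two small tables.

| flask | substrate | remark | time |
|---|---|---|---|
| north-east | 0.082 M | run made earlier |  |
| east | 1.3 M | run made earlier |  |
| Thursday's | 0.060 M |  | 4.0 min |
| Saturday's | 0.80 M |  | 4.0 min |
| Sunday's | 0.25 M |  | 4.0 min |
| Tuesday's | 0.50 M |  | 4.0 min |
| Wednesday's | 1.0 M |  | 4.0 min |
| Friday's | 0.080 M |  | 4.0 min |

| run | time / s | ring / % | open dimer / % |
|---|---|---|---|
| north-east | 10.0 | 3 | 4 |
| north-east | 25.0 | 7 | 0 |
| north-east | 40.0 | 9 | 2 |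
| north-east | 60.0 | 11 | 2 |
| north-east | 90.0 | 13 | 2 |
| north-east | 120 | 17 | 6 |
| east | 20.0 | 4 | 28 |
| east | 40.0 | 8 | 35 |
| east | 60.0 | 6 | 32 |
| east | 80.0 | 11 | 33 |
| east | 90.0 | 8 | 35 |
| east | 120 | 8 | 33 |

(standard deviation of a reading: 2 percentage points)

- in percentages every species weighs as the substrate in it: one open dimer counts as two
- the earlier runs were read with a standard deviation of 2 percentage points
- a reading or a percentage of ring counts all its forms, free or not

1. the flasks by share of ring in all that became ring or open dimer, highest first, at 4.0 min (Thursday's / Saturday's / Sunday's / Tuesday's / Wednesday's / Friday's)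
2. the share of ring in all that became ring or open dimer of the flask you put first, at 4.0 min
3. the share of ring in all that became ring or open dimer of the flask you put last, at 4.0 min

Summed over its readings, open dimer over ring comes to 0.267 in the north-east run and 4.36 in the east run. I read this as a comparison of two rates: I assume ring takes one substrate and open dimer two, so their ratio should rise in step with concentration. The east charge is 15.9 times the north-east charge, and the east ratio is 16.3 times the north-east ratio, which fits.

So I divide each charge by its ratio, which gives 0.307 M for north-east and 0.298 M for east, though the north-east dimer readings lie close to the scatter of 2 percentage points. The mean is 0.303 M; I call it the crossover concentration, the charge at which ring and open dimer gain equal percentages. The share of ring, the selectivity, is then crossover over crossover plus charge.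

Now the drift. In the east run ring reads 8% at 40.0 s and 8% at 120 s, and open dimer reads 35% and 33%, but with a scatter of 2 points on each reading these pairs cannot tell me whether the comparison drifts. The asked time is also twice the last reading, so holding the crossover fixed is my commitment, not a reading. It puts the flasks in order of rising charge, with Thursday's first at 83.5% and Wednesday's last at 23.3%.

The forecast gives Thursday's > Friday's > Sunday's > Tuesday's > Saturday's > Wednesday's, with 84% and 24%, on the ground that “Ring forms first-order and open dimer second-order, so ring loses ground as concentration rises”.

The flasks give Thursday's > Friday's > Sunday's > Tuesday's > Saturday's > Wednesday's, from 86.7% down to 41.7%.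

    substrate + ring ⇌ idle adduct, settled at all times (K = 120 L mol⁻¹)
    substrate ⇌ ring (K = 0.530, k = 0.00460 s⁻¹)
    substrate ⇌ dormant form (K = 2.00, k = 0.0260 s⁻¹)
    2 substrate ⇌ open dimer (K = 7.60 L mol⁻¹, k = 0.0140 L mol⁻¹ s⁻¹)

Read back from the results, the crossover concentration is 0.392 M for Thursday's and 0.717 M for Wednesday's, against my 0.303 M. In Wednesday's, ring goes from 13.8% at 2.00 min to 19.2% at 4.00 min, while open dimer goes from 28.1% to 26.8%. For a flask like Thursday's charged with 0.24 M, my crossover gives 55.8%; that flask stands at 69.4%, with ring, all its forms counted, at 22.1% and open dimer at 9.78%.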